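The reading comes at 10 h, and the question is where the X charged in this flask stands by then.

- dawn: X 0.40 M; E 1.44 M; run made earlier
- flask: X 0.80 M; E 1.44 M; time 10 h

dawn run (percent of the X charged)

| time / min | X / % | Q / % |
|---|---|---|
| 5.00 | 89.8 | 1.6 |
| 15.0 | 70.4 | 6.8 |
| 30.0 | 44.8 | 20.6 |
| 40.0 | 27.1 | 30.4 |
| 60.0 | 0 | 50.9 |

(readings scatter by 0.5 percentage points)

1. amount of X at 10 h, in percent of the X charged (only what is still solid)
2. amount of Q at 10 h, in percent of the X charged
3. amount of Z at 10 h, in percent of the X charged
4. amount of D at 10 h, in percent of the X charged

- solid, in amounts per volume of the solution: X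
- at the start none of X is in solution

In the dawn run the solid falls steadily between the first and fourth readings, at a pace equal to 0.537 /h of this flask's charge. By my own reckoning the solid here therefore lasts about 1.86 h, shorter than the 10 h. X is the limiting reagent for the first E it takes, charged in less than E, so I balance against it. The spare E is 80.0%: the E charged beyond one per X, as a fraction of the X charge. If D costs a second E, then late in the run D is the spare E less the E still left, so E left is the reading to watch.

The forecast gives solid X 0%, Q 60%, Z 10% and D 28%, and it says “Z and D were never measured, so the split is a guess”.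

This flask gives solid X 0%, Q 58.3%, Z 0.640% and D 41.0%. The forecast is 9.4 percentage points high on Z and 13 points low on D.

    J + E → Q (k = 1.80 /M/h)
    J + E → Z (k = 0.710 /M/h)
    E + Q → D (k = 0.0550 /M/h)
    E + Z → D (k = 1.10 /M/h)
    X ⇌ J, rate k5*(cs5 - [J]) while solid is left; crystals form when [J] > cs5 (solubility = 0.570 M, k = 0.890 /h)

The scheme makes Q and Z cost one E per X, and D two. In this flask at 10.0 h, E left is 22% of its own charge, which is 39.0% of the X charge, so the spare E of 80.0% less that is about 41.0%; this is the same balance as the 41.0% of D, not a separate test of it. The neighbouring flask with 2.4 M of E has a spare E of 200%. Its E left, 46% of its own charge, is 139% of the X charge, so the difference is 61.4%, and that flask holds D at 61.4%.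

The data come from a simulation on assumed constants.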